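The runs are simulated for an exercise; scatter was added.

0.961 M is the number to carry: the rival concentration, meaning the amount of first nucleophile at which target stands at half its ceiling, with second nucleophile at 0.20 M.

| flask | substrate | first nucleophile | second nucleophile | remark | time |
|---|---|---|---|---|---|
| theta | 0.10 M | 0.40 M | 0.20 M | run made earlier |  |
| delta | 0.10 M | 0.20 M | 0.20 M | run made earlier |  |
| epsilon | 0.10 M | 0.80 M | 0.20 M | run made earlier |  |
| ash | 0.10 M | 0.400 M (fed, over 2.5 min) | 0.200 M | all else is in the flask from the start; the feed brings no volume worth counting | 4.0 min |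
| birch | 0.10 M | 0.400 M | 0.200 M | everything together at the start | 4.0 min |
| oak | 0.10 M | 0.400 M (in portions, 4, over 2.5 min) | 0.200 M | first portion at the start, last at 2.5 min | 4.0 min |
| maple | 0.10 M | 0.400 M | 0.200 M (fed, over 2.5 min) | all else is in the flask from the start; the feed brings no volume worth counting | 4.0 min |

| run | time / min | target / % |
|---|---|---|
| theta | 0.250 | 3.5 |
| theta | 0.833 | 10.2 |
| theta | 1.33 | 14.0 |
| theta | 2.00 | 16.2 |
| theta | 3.00 | 17.4 |
| theta | 4.00 | 17.1 |
| delta | 0.200 | 1.3 |
| delta | 0.333 | 2.6 |
| delta | 0.500 | 4.0 |
| delta | 0.833 | 5.6 |
| delta | 1.33 | 8.2 |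
| delta | 2.50 | 10.2 |
| epsilon | 0.200 | 3.9 |
| epsilon | 0.333 | 7.5 |
| epsilon | 0.500 | 11.6 |
| epsilon | 0.833 | 16.6 |
| epsilon | 1.33 | 22.0 |
| epsilon | 2.50 | 26.9 |

(standard deviation of a reading: 0.3 percentage points)

- the flask with the highest amount of target, in percent of the substrate charged ("all alike" if they lie within 1.5 percentage points) (ash / birch / oak / maple / all alike)
- final target, as a percentage of the substrate charged, in ash
- final target, as a percentage of the substrate charged, in birch
- final target, as a percentage of the substrate charged, in oak
- final target, as a percentage of the substrate charged, in maple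

You get it from the delta and epsilon readings at 2.50 min, taking target as ceiling × first nucleophile / (first nucleophile + rival concentration), with a ceiling of 59.2%. Theta, kept out of that step, comes to 17.4% against its reading of 17.4% at 3.00 min.

I assume the rival concentration scales with second nucleophile, a selectivity factor of 4.81, and look at the flask when substrate typically reacts, 0.868 min in, from the climb in epsilon. By then ash has received 0.139 M of first nucleophile, which gives 7.47%. Now put that answer back. I reckon about 0.0617 M of substrate reacted by then, 87.4% of it with second nucleophile, which leaves about 0.146 M of second nucleophile, so my figure for ash becomes 9.78%.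

Oak I put beside ash, and birch repeats theta. Maple, by the same two rounds, gives 32.3%, then 39.6%; that is shaky, since no run varied second nucleophile.

The forecast named maple, with 7.5%, 17.3%, 9% and 27% for ash, birch, oak and maple: “Feeding the second nucleophile spares substrate”. The flasks give ash 9.81%, birch 16.5%, oak 10.2% and maple 25.1%, so maple leads.

    intermediate → side product (k = 0.0222 s⁻¹)
    first nucleophile + intermediate → target (k = 0.175 M⁻¹ s⁻¹)
    substrate → intermediate (k = 0.0124 s⁻¹)
    second nucleophile + intermediate → other capture product (k = 0.862 M⁻¹ s⁻¹)
    target → over-reaction product (k = 0.00257 s⁻¹)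
    target ⇌ isomer of the product (K = 0.130, k = 0.00386 s⁻¹)

Ash lands on my second round, but maple falls below its reckoning. Read back through the ceiling, maple's result corresponds to an apparent rival concentration of 0.543 M, against the 0.961 M read from the runs with second nucleophile charged at the start. Keep that value for the neighbour of maple charged with 1.0 M of first nucleophile, and you reckon 38.4%. That neighbour holds 37.1% of target at 4.00 min.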